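The route cuts the C2–C3 bond. The quaternary carbon C3 carries a methyl group, an oxygen, the vinyl carbon C2 and the carbinol carbon C4. This is the substitution pattern of lactic acid, with C2 in place of the α-hydrogen and C4 as the former carboxyl carbon. The key step is an aldol addition of the lithium enolate of the five-membered cis pivalaldehyde acetal of (S)-lactic acid to acetaldehyde. It forms this bond and fixes C3 as R in one operation. Its precursor is (2S,5S)-2-tert-butyl-5-methyl-1,3-dioxolan-4-one. The prenyl chain is then attached by opening a C4–C5 epoxide, so that no metathesis catalyst ever meets the 1,6-diene.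

Key step: step 2

Remarks on the chemistry:
- Atoms are numbered along the octadiene chain: C1=C2 vinyl, C3 quaternary, C4 acyloxy methine, C5 methylene, C6=C7 prenyl alkene. The target is (3R,4S) with an E cinnamate.
- (S)-Lactic acid leads to 3R, because the vinyl carbon takes the spatial place of the α-hydrogen.
- C1=C2 and C6=C7 form a 1,6-diene that would ring-close to a cyclopentene on a ruthenium carbene. The prenyl group is therefore brought in whole by a Grignard reagent.

Step 1
Reactants: 1 (S)-lactic acid; 2 pivalaldehyde
Product: 3 (2S,5S)-2-tert-butyl-5-methyl-1,3-dioxolan-4-one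
Conditions: TsOH·H2O (cat.), H2SO4 (cat.), pentane, reflux, Dean–Stark; recrystallisation from pentane/Et2O, −78 °C
Reagents that add atoms: none
Why: Acid-catalysed acetalisation of an α-hydroxy acid with azeotropic removal of water is reversible, so the cis isomer with both substituents on the same ring face should predominate and be obtained pure by cold crystallisation, the acetal carbon being set as S under thermodynamic control by the lactate centre.

Step 2
Reactants: 3 (2S,5S)-2-tert-butyl-5-methyl-1,3-dioxolan-4-one; 4 acetaldehyde
Product: 6 (2S,5R)-2-tert-butyl-5-(1-hydroxyethyl)-5-methyl-1,3-dioxolan-4-one (both epimers at the carbinol carbon), via lithium enolate 5 (not isolated)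
Conditions: LiN(iPr)2 (1.05 equiv), THF, −78 °C, 3 added to the base; then MeCHO (1.5 equiv), −78 °C; AcOH/THF quench at −78 °C
Reagents that add atoms: none
Why: LiN(iPr)2 removes the ring C5 hydrogen to give the planar lithium enolate 5, in which the lactate stereocentre is erased and the chirality is held only by the acetal carbon. The enolate adds to acetaldehyde through a closed lithium-chelated six-membered transition state, an aldol addition of the self-regeneration-of-stereocentres type that is established for dioxolanone enolates with alkyl halides, aldehydes and ketones. No ring is closed; the only skeletal bond formed is C2–C3 of the target. The new quaternary centre is controlled by the tert-butyl group, which shields one face of the five-membered ring, so the aldehyde should enter anti to it and take the place of the former hydrogen, giving 5R (later 3R). The selectivity needed is facial selectivity of the enolate; the carbinol configuration is uncontrolled and irrelevant because that carbon becomes sp2 in step 3. Adding 3 to the base and quenching cold with acid should suppress enolate self-condensation and retro-aldol cleavage.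

Step 3
Reactants: 6 (2S,5R)-2-tert-butyl-5-(1-hydroxyethyl)-5-methyl-1,3-dioxolan-4-one
Product: 7 (2S,5R)-2-tert-butyl-5-ethenyl-5-methyl-1,3-dioxolan-4-one
Conditions: Burgess reagent [methyl N-(triethylammoniosulfonyl)carbamate, 1.5 equiv], toluene, 70 °C
Reagents that add atoms: none
Why: The Burgess dehydration is a syn elimination (Ei) of the intermediate sulfamate, and because the carbinol carbon sits next to a quaternary carbon the only β-hydrogens are those of the methyl group, so both carbinol epimers should converge on the single terminal alkene C1=C2 without touching the acetal or the quaternary centre.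

Step 4
Reactants: 7 (2S,5R)-2-tert-butyl-5-ethenyl-5-methyl-1,3-dioxolan-4-one
Product: 8 methyl (2R)-2-hydroxy-2-methylbut-3-enoate
Conditions: NaOMe (0.1 equiv), MeOH, 0 °C to rt; careful concentration (volatile product)
Reagents that add atoms: methanol, CO
Why: Catalytic methoxide attacks the activated lactone carbonyl (transesterification), the hemiacetal alkoxide so released expels pivalaldehyde, and the quaternary centre has no α-hydrogen and cannot epimerise.

Step 5
Reactants: 8 methyl (2R)-2-hydroxy-2-methylbut-3-enoate
Product: 9 methyl (2R)-2-methyl-2-[(triethylsilyl)oxy]but-3-enoate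
Conditions: Et3SiOTf (1.3 equiv), 2,6-lutidine (2 equiv), CH2Cl2, 0 °C to rt
Reagents that add atoms: triethylsilyl trifluoromethanesulfonate, CC[Si](CC)(CC)OS(=O)(=O)C(F)(F)F
Why: Silyl triflates with 2,6-lutidine silylate even tertiary α-hydroxy esters (O-silylation), and the triethylsilyl ether masks the tertiary hydroxyl through the organolithium, borane and Grignard steps yet is removable by fluoride.

Step 6
Reactants: 9 methyl (2R)-2-methyl-2-[(triethylsilyl)oxy]but-3-enoate; 10 chloroiodomethane
Product: 12 (3R)-1-chloro-3-methyl-3-[(triethylsilyl)oxy]pent-4-en-2-one, via lithium hemiketal alkoxide 11 (not isolated)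
Conditions: ICH2Cl (2 equiv), MeLi·LiBr (1.9 equiv, slow addition to the mixture), THF, −78 °C; AcOH/THF quench at −78 °C
Reagents that add atoms: none
Why: Chloromethyllithium, formed by iodine–lithium exchange in the presence of the ester (Barbier conditions), should add once to give the chelated tetrahedral adduct 11, which persists at −78 °C and collapses to the ketone only on the cold acidic quench (carbenoid homologation of an ester to an α-chloro ketone, known for α-alkoxy esters); the neighbouring centre is quaternary and cannot epimerise.

Step 7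
Reactants: 12 (3R)-1-chloro-3-methyl-3-[(triethylsilyl)oxy]pent-4-en-2-one
Product: 14 triethyl{[(2R)-2-[(2S)-oxiran-2-yl]but-3-en-2-yl]oxy}silane, via chlorohydrin 13 (not isolated)
Conditions: (R)-1-methyl-3,3-diphenyltetrahydro-1H,3H-pyrrolo[1,2-c][1,3,2]oxazaborole (0.3 equiv), catecholborane (1.8 equiv), toluene, −78 to −30 °C; then MeOH, 2 M aq. NaOH, rt
Reagents that add atoms: none
Why: The oxazaborolidine-catalysed (Corey–Bakshi–Shibata) reduction distinguishes the bulky quaternary carbon (large group) from the chloromethyl group (small group), so the R-configured catalyst should set the oxygen-bearing carbon C4 under reagent control in the sense needed for 4S (descriptor R in the chlorohydrin, where CH2Cl outranks C3), catecholborane leaving the vinyl group untouched, and the alkoxide then closes the oxirane by intramolecular Williamson displacement of chloride without touching that centre.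

Step 8
Reactants: 14 triethyl{[(2R)-2-[(2S)-oxiran-2-yl]but-3-en-2-yl]oxy}silane; 15 2-methylprop-1-enylmagnesium bromide
Product: 16 (3R,4S)-3,7-dimethyl-3-[(triethylsilyl)oxy]octa-1,6-dien-4-ol
Conditions: 15 (2.5 equiv, THF solution), CuI (10 mol %), THF, −30 to 0 °C; sat. aq. NH4Cl at 0 °C
Reagents that add atoms: none
Why: The copper-catalysed Grignard opening of a terminal epoxide is an SN2 attack at the unsubstituted carbon C5, which forms the C5–C6 bond, delivers the whole prenyl chain with its trisubstituted alkene already in place and leaves the C4 configuration untouched.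

Step 9
Reactants: 16 (3R,4S)-3,7-dimethyl-3-[(triethylsilyl)oxy]octa-1,6-dien-4-ol
Product: 17 (3R,4S)-3,7-dimethylocta-1,6-diene-3,4-diol
Conditions: Bu4NF (1.5 equiv), THF, 0 °C to rt
Reagents that add atoms: none
Why: Fluoride cleaves the Si–O bond of the tertiary triethylsilyl ether (desilylation) at a stage where no ester is present, so neither acyl migration nor elimination can interfere.

Step 10
Reactants: 18 p-coumaric acid
Product: 20 (E)-3-{4-[(tert-butyldimethylsilyl)oxy]phenyl}prop-2-enoic acid, via bis-silyl derivative 19 (not isolated)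
Conditions: t-BuMe2SiCl (2.4 equiv), imidazole (5 equiv), DMF, rt; then AcOH/THF/H2O (3:1:1), rt
Reagents that add atoms: tert-butyldimethylsilyl chloride, CC(C)(C)[Si](C)(C)Cl
Why: Silylation of both the phenol and the carboxyl group followed by mild hydrolysis of the far more labile silyl ester (protection of a phenol as an aryl silyl ether) should leave the acid free for coupling and the E alkene unchanged.

Step 11
Reactants: 17 (3R,4S)-3,7-dimethylocta-1,6-diene-3,4-diol; 20 (E)-3-{4-[(tert-butyldimethylsilyl)oxy]phenyl}prop-2-enoic acid
Product: 21 (3R,4S)-3-hydroxy-3,7-dimethylocta-1,6-dien-4-yl (E)-3-{4-[(tert-butyldimethylsilyl)oxy]phenyl}prop-2-enoate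
Conditions: DCC (1.2 equiv), DMAP (0.3 equiv), CH2Cl2, 0 °C to rt
Reagents that add atoms: none
Why: The carbodiimide/DMAP (Steglich) esterification should acylate the secondary C4 hydroxyl while the neighbouring tertiary C3 hydroxyl is too hindered to compete, and because the C4–O bond is not broken the configuration is retained.

Step 12
Reactants: 21 (3R,4S)-3-hydroxy-3,7-dimethylocta-1,6-dien-4-yl (E)-3-{4-[(tert-butyldimethylsilyl)oxy]phenyl}prop-2-enoate
Product: 22 (3R,4S)-3-acetoxy-3,7-dimethylocta-1,6-dien-4-yl (E)-3-{4-[(tert-butyldimethylsilyl)oxy]phenyl}prop-2-enoate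
Conditions: Ac2O (5 equiv), DMAP (1 equiv), Et3N (6 equiv), CH2Cl2, rt to 35 °C
Reagents that add atoms: acetic anhydride, CC(=O)OC(C)=O
Why: DMAP-catalysed acylation with excess anhydride (nucleophilic catalysis through the N-acetylpyridinium ion) is the standard way to acetylate hindered tertiary allylic alcohols, and the absence of alkoxide or strong acid should keep the C4 cinnamate from migrating and the tertiary allylic centre from ionising.

Step 13
Reactants: 22 (3R,4S)-3-acetoxy-3,7-dimethylocta-1,6-dien-4-yl (E)-3-{4-[(tert-butyldimethylsilyl)oxy]phenyl}prop-2-enoate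
Product: 23 (3R,4S)-3-acetoxy-3,7-dimethylocta-1,6-dien-4-yl (E)-3-(4-hydroxyphenyl)prop-2-enoate (target)
Conditions: Bu4NF (1.1 equiv), AcOH (1.2 equiv), THF, 0 °C
Reagents that add atoms: none
Why: The aryl silyl ether of an electron-poor phenol is cleaved rapidly by acetic acid-buffered fluoride at 0 °C (desilylation), conditions under which the tertiary allylic acetate, the cinnamate ester and both stereocentres should stay intact.

Compound list
1 | (S)-lactic acid | C[C@H](O)C(=O)O | starting material
2 | pivalaldehyde (2,2-dimethylpropanal) | CC(C)(C)C=O | starting material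
3 | (2S,5S)-2-tert-butyl-5-methyl-1,3-dioxolan-4-one (cis) | C[C@@H]1O[C@H](C(C)(C)C)OC1=O | intermediate
4 | acetaldehyde | CC=O | starting material
5 | lithium (2S)-2-tert-butyl-5-methyl-1,3-dioxol-4-olate (enolate of 3) | CC1=C([O-])O[C@@H](C(C)(C)C)O1.[Li+] | intermediate (not isolated)
6 | (2S,5R)-2-tert-butyl-5-(1-hydroxyethyl)-5-methyl-1,3-dioxolan-4-one, both epimers at the carbinol carbon | C[C@]1(C(C)O)O[C@H](C(C)(C)C)OC1=O | intermediate
7 | (2S,5R)-2-tert-butyl-5-ethenyl-5-methyl-1,3-dioxolan-4-one | C=C[C@@]1(C)O[C@H](C(C)(C)C)OC1=O | intermediate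
8 | methyl (2R)-2-hydroxy-2-methylbut-3-enoate | C=C[C@@](C)(O)C(=O)OC | intermediate
9 | methyl (2R)-2-methyl-2-[(triethylsilyl)oxy]but-3-enoate | C=C[C@@](C)(O[Si](CC)(CC)CC)C(=O)OC | intermediate
10 | chloroiodomethane | ClCI | starting material
11 | lithium (3R)-1-chloro-2-methoxy-3-methyl-3-[(triethylsilyl)oxy]pent-4-en-2-olate, mixed at C2 | C=C[C@@](C)(O[Si](CC)(CC)CC)C([O-])(OC)CCl.[Li+] | intermediate (not isolated)
12 | (3R)-1-chloro-3-methyl-3-[(triethylsilyl)oxy]pent-4-en-2-one | C=C[C@@](C)(O[Si](CC)(CC)CC)C(=O)CCl | intermediate
13 | (2R,3R)-1-chloro-3-methyl-3-[(triethylsilyl)oxy]pent-4-en-2-ol | C=C[C@@](C)(O[Si](CC)(CC)CC)[C@H](CCl)O | intermediate (not isolated)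
14 | triethyl{[(2R)-2-[(2S)-oxiran-2-yl]but-3-en-2-yl]oxy}silane | C=C[C@@](C)(O[Si](CC)(CC)CC)[C@@H]1CO1 | intermediate
15 | 2-methylprop-1-enylmagnesium bromide | CC(C)=C[Mg]Br | starting material
16 | (3R,4S)-3,7-dimethyl-3-[(triethylsilyl)oxy]octa-1,6-dien-4-ol | C=C[C@@](C)(O[Si](CC)(CC)CC)[C@H](CC=C(C)C)O | intermediate
17 | (3R,4S)-3,7-dimethylocta-1,6-diene-3,4-diol | C=C[C@@](C)(O)[C@H](CC=C(C)C)O | intermediate
18 | p-coumaric acid, (E)-3-(4-hydroxyphenyl)prop-2-enoic acid | OC(=O)/C=C/c1ccc(O)cc1 | starting material
19 | tert-butyldimethylsilyl (E)-3-{4-[(tert-butyldimethylsilyl)oxy]phenyl}prop-2-enoate | CC(C)(C)[Si](C)(C)OC(=O)/C=C/c1ccc(O[Si](C)(C)C(C)(C)C)cc1 | intermediate (not isolated)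
20 | (E)-3-{4-[(tert-butyldimethylsilyl)oxy]phenyl}prop-2-enoic acid | OC(=O)/C=C/c1ccc(O[Si](C)(C)C(C)(C)C)cc1 | intermediate
21 | (3R,4S)-3-hydroxy-3,7-dimethylocta-1,6-dien-4-yl (E)-3-{4-[(tert-butyldimethylsilyl)oxy]phenyl}prop-2-enoate | C=C[C@@](C)(O)[C@H](CC=C(C)C)OC(=O)/C=C/c1ccc(O[Si](C)(C)C(C)(C)C)cc1 | intermediate
22 | (3R,4S)-3-acetoxy-3,7-dimethylocta-1,6-dien-4-yl (E)-3-{4-[(tert-butyldimethylsilyl)oxy]phenyl}prop-2-enoate | C=C[C@@](C)(OC(C)=O)[C@H](CC=C(C)C)OC(=O)/C=C/c1ccc(O[Si](C)(C)C(C)(C)C)cc1 | intermediate
23 | (3R,4S)-3-acetoxy-3,7-dimethylocta-1,6-dien-4-yl (E)-3-(4-hydroxyphenyl)prop-2-enoate | C=C[C@@](C)(OC(C)=O)[C@H](CC=C(C)C)OC(=O)/C=C/c1ccc(O)cc1 | target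

Total step count: 13.
Longest linear sequence: 12 steps (steps 1 to 9 and 11 to 13, from 1 to 23); step 10 is a one-step side branch.

Steps most likely to fail

Step 6. The carbenoid may decompose faster than it adds to the hindered α-quaternary ester, or the tetrahedral adduct may collapse early so that a second carbenoid adds. The fallback sets out from 9 and uses an aldehyde as the electrophile. Reduction with i-Bu2AlH (CH2Cl2, −78 °C) should give (2R)-2-methyl-2-[(triethylsilyl)oxy]but-3-enal F1. Chloromethyllithium made in the flask (ICH2Cl, MeLi·LiBr, THF, −78 °C) is added to this far more electrophilic carbonyl and the mixture is quenched cold with AcOH. This keeps the chlorohydrin (3R)-1-chloro-3-methyl-3-[(triethylsilyl)oxy]pent-4-en-2-ol F2 as a mixture of C2 epimers. Oxidation with Dess–Martin periodinane (NaHCO3, CH2Cl2, rt) erases that carbinol centre and comes back to the route at 12.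

Step 7. Facial selectivity in the hydride transfer may be poor if the catalyst does not tell the two ketone substituents apart well enough or the C3 centre works against it, and the hindered ketone may react slowly. The fallback sets out from 12 and replaces the selective reduction by a resolution. Reduction without control (NaBH4, MeOH, −20 °C) should give the chlorohydrin epimer mixture F2 again, and NaOH in the same flask closes it to triethyl{[(2R)-2-(oxiran-2-yl)but-3-en-2-yl]oxy}silane F3, a mixture at the oxirane carbon. A hydrolytic kinetic resolution follows, with [N,N'-bis(3,5-di-tert-butylsalicylidene)-1,2-cyclohexanediaminato]cobalt acetate (trivalent cobalt, about 2 mol %) and water (0.55 equiv) at 0 °C to rt. It should open only the epimer with the R-configured oxirane carbon to (2R,3R)-3-methyl-3-[(triethylsilyl)oxy]pent-4-ene-1,2-diol F4, which is removed by chromatography. The catalyst enantiomer that spares the S-configured oxirane would be assigned on a test scale with both antipodes. The fallback comes back to the route at 14.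

Step 3. The syn elimination of the sulfamate may be sluggish next to the electron-poor quaternary carbon, with displacement at the carbinol carbon or retro-aldol cleavage competing on heating. The fallback sets out from 6 and goes through the ketone. Dess–Martin periodinane (CH2Cl2, rt) should oxidise both epimers to (2S,5R)-5-acetyl-2-tert-butyl-5-methyl-1,3-dioxolan-4-one F5. Its only enolisable position is the methyl group, so KN(SiMe3)2 and PhNTf2 (THF, −78 °C) should give (2S,5R)-2-tert-butyl-5-methyl-5-[1-(trifluoromethylsulfonyloxy)ethenyl]-1,3-dioxolan-4-one F6. Formate hydrogenolysis of the vinyl triflate (Pd(OAc)2, PPh3, Bu3N, HCO2H, DMF, 60 °C) then comes back to the route at 7.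

Further compounds
F1 | step 6 | (2R)-2-methyl-2-[(triethylsilyl)oxy]but-3-enal | C=C[C@@](C)(O[Si](CC)(CC)CC)C=O
F2 | step 6 | (3R)-1-chloro-3-methyl-3-[(triethylsilyl)oxy]pent-4-en-2-ol, mixture of C2 epimers | C=C[C@@](C)(O[Si](CC)(CC)CC)C(O)CCl
F3 | step 7 | triethyl{[(2R)-2-(oxiran-2-yl)but-3-en-2-yl]oxy}silane, mixture at the oxirane carbon | C=C[C@@](C)(O[Si](CC)(CC)CC)C1CO1
F4 | step 7 | (2R,3R)-3-methyl-3-[(triethylsilyl)oxy]pent-4-ene-1,2-diol | C=C[C@@](C)(O[Si](CC)(CC)CC)[C@@H](CO)O
F5 | step 3 | (2S,5R)-5-acetyl-2-tert-butyl-5-methyl-1,3-dioxolan-4-one | C[C@]1(C(C)=O)O[C@H](C(C)(C)C)OC1=O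
F6 | step 3 | (2S,5R)-2-tert-butyl-5-methyl-5-[1-(trifluoromethylsulfonyloxy)ethenyl]-1,3-dioxolan-4-one | C[C@]1(C(=C)OS(=O)(=O)C(F)(F)F)O[C@H](C(C)(C)C)OC1=O
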